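# Proposed synthesis of (2S)-5-hydroxy-2-(2-hydroxy-6-methoxyphenyl)-6,7,8-trimethoxychroman-4-one

## Analysis of the target

The target is a flavanone: a chroman-4-one in which the pyranone ring C is fused to benzene ring A and carries aryl ring B at C2. Ring A is fully substituted, with a hydroxyl at C5, methoxy groups at C6, C7 and C8, the ring oxygen O1 on C8a and the ketone carbon C4 on C4a. Ring B is 1,2,3-trisubstituted, with a hydroxyl at C2′ and a methoxy group at C6′ on either side of the carbon bonded to C2. The only stereocentre is C2, which is S (O1 > C1′ > C3 > H) and has no other centre to relate to. C2 is benzylic, α to O1 and β to the ketone, so base can open ring C by retro-oxa-Michael reaction to a 2′-hydroxychalcone that recloses without stereocontrol. Acid can ionise the C2–O1 bond, because the two ortho oxygens of ring B stabilise a C2 cation strongly. The difficulty is therefore to set C2 without passing through a chalcone, to assemble the hexasubstituted ring A, and to tell the C5 hydroxyl from three methoxy groups and the C2′ hydroxyl from the C6′ methoxy group. The strategy rests on one feature: O1 and C4 sit on the adjacent ring A carbons C8a and C4a, so O1=C8a–C4a=C4 is an ortho-quinone methide heterodiene, and C2–C3 is the double bond of a ring B styrene.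

## Retrosynthetic reasoning

**15 back to 13.** The methyl–oxygen bond at C5 and the benzyl–oxygen bond at C2′ are cut last. The C5 methoxy group is the only one peri to the C4 ketone, so a chelating boron Lewis acid can pick it out from the other four. The ring B hydroxyl travels as a benzyl ether, which survives every earlier acid step and falls to the same Lewis acid. Both free phenols thus appear only in the final operation, via the mono-deprotected 14, and the forward step must cleave two ethers without opening the C2–O1 bond.

**13 back to 12 and 11.** No skeletal bond is cut here; only the oxidation level at C4 is adjusted, ketone from alcohol from methyl ether. The ether level is what the cycloaddition delivers. It keeps ring C free of a β-aryloxy ketone, and with it free of the retro-oxa-Michael pathway, until two steps from the end. The C4 centre is disposable, so both epimers of 12 serve.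

**11 back to 6 and 9 through 10.** The bonds O1–C2 and C3–C4 are cut. These are the two bonds that join ring C to two simple aromatic pieces, each derived from a commercial benzaldehyde or phenol. Any other cut, such as C2–C1′ or a bond within ring A or ring B, would mean building an aromatic ring that can be bought. The gain is full convergence and the creation of C2 in the bond-forming event itself, under a chiral counter-anion, with no chalcone on the path. The forward reaction has to ionise acetal 6 to heterodiene 10, add styrene 9 with the right regiochemistry, and select one face of the styrene.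

**6 back to 4 and 5, and 4 back to 1.** The two acetal C–O bonds are cut to aldehyde 4 and orthoformate 5. In 4 the C3 methoxy C–O bond is cut to bromide 3, the C–Br bond to 2, and the formyl C–C bond to phenol 1. Formylation comes first because the two ortho positions of 1 are equivalent, and the aldehyde then leaves exactly one open ring position for bromine. This order avoids double bromination and avoids handling an air-sensitive tetra-alkoxyphenol.

**9 back to 8 and 7.** The vinyl C=C bond is cut by Wittig methylenation to aldehyde 8, and the benzyl ether to the commercial salicylaldehyde 7. Ring B arrives with its 1,2,3-pattern already in place.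

## Alternatives that were turned down

**Alternative 1:** ring B built by benzannulation. The disconnection runs through ring B at C1′–C6′ and C2′–C3′, giving cyclobut-2-en-1-one A3 and a siloxyalkyne already bonded to C2, (2S)-5,6,7,8-tetramethoxy-2-[(triisopropylsilyloxy)ethynyl]chroman-4-one A2.
- Forward key step: heating opens A3 to a vinylketene, which adds to the ynol ether in a [2+2] sense. The new cyclobutenone opens again and closes by 6π electrocyclisation to (S)-2-[2-hydroxy-6-(triisopropylsilyloxy)phenyl]-5,6,7,8-tetramethoxychroman-4-one A1, with the free hydroxyl and the silyl ether flanking C1′.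
- For: the two ring B oxygens emerge already differentiated, the cascade is thermal and needs neither acid nor base, and C2 would be set beforehand by known asymmetric conjugate chemistry on a chromone. On this point it is stronger than the chosen route, whose enantiocontrol is unproven.
- Against: it builds from scratch an aromatic ring that is commercial with the right pattern in 7. A2 is a fragile β-alkoxy ketone carrying an ynol ether, and it needs a multistep ester homologation under strong base that the C4 ketone does not tolerate unprotected. A3 is volatile and polymerises. The ketene intermediates can be intercepted by the enolisable ketone.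
- After A1, O-methylation under base, desilylation and the same C5 demethylation still remain, so the sequence is several steps longer and linear. The chosen route offers a convergent ten-step sequence instead.

**Alternative 2:** ring A grown by squarate ring expansion. The disconnection is at C4a–C5 of ring A, with C8–C8a made earlier by adding a metalated dihydropyran to a squaric ester. The precursor is 4-[(2S,4S)-4-(tert-butyldimethylsilyloxy)-2-(2-isopropoxy-6-methoxyphenyl)-3,4-dihydro-2H-pyran-6-yl]-2,3,4-trimethoxycyclobut-2-en-1-one A5.
- Forward key step: heating A5 in toluene opens the four-membered ring to a dienylketene, which closes by 6π electrocyclisation onto the enol ether double bond. Tautomerisation gives (2S,4S)-2-(2-isopropoxy-6-methoxyphenyl)-4-(tert-butyldimethylsilyloxy)-5-hydroxy-6,7,8-trimethoxychroman A4.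
- For: the hexasubstitution of ring A is fixed by the mechanism, and the C5 hydroxyl arises free and distinct from the three methoxy groups. Here it is stronger than the chosen route, which needs a late chelation-controlled demethylation.
- Against: A5 needs an enantioenriched 2-aryl-4-silyloxydihydropyran, metalation at C6 next to an acid-labile benzylic acetal-like C2, addition to the squarate and O-methylation. That is six or more linear steps before the key step.
- After A4, the silyl group must be removed, C4 oxidised in the presence of a free, very electron-rich phenol that is itself prone to quinone formation, and the isopropyl ether cleaved with a Lewis acid. The risk to C2 in the endgame therefore remains. The chosen route makes ring A from phenol 1 in three ordinary steps and joins the halves in one operation.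

**Alternative 3:** oxa-Michael closure onto an acylquinone. The disconnection is O1–C8a, giving the ketol 2-[(3S)-3-(2-benzyloxy-6-methoxyphenyl)-3-hydroxypropanoyl]-5,6-dimethoxy-1,4-benzoquinone A7.
- Forward key step: the C2 hydroxyl adds 6-endo to the quinone carbon next to the acyl group, and enolisation gives the hydroquinone (S)-2-[2-(benzyloxy)-6-methoxyphenyl]-5,8-dihydroxy-6,7-dimethoxychroman-4-one A6.
- For: C2 would be a secondary alcohol set by well-known asymmetric aldol or reduction chemistry and carried through with retention, since its C–O bond is not touched. The closure is regiochemically unambiguous and the C5 hydroxyl arises free. Stereocontrol is on firmer ground than in the chosen route.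
- Against: A7 joins an unstable acylquinone to a β-hydroxy ketone that can dehydrate or undergo retro-aldol cleavage, and its benzylic alcohol on a 2,6-dialkoxyphenyl ring ionises easily. The quinone must be generated by oxidation in the presence of that alcohol and the electron-rich ring B.
- A6 still needs selective methylation of the C8 hydroxyl under base, the very conditions that open flavanones to chalcones. The ring A precursor also needs more steps than 4. The chosen route installs all ring A oxygens at their final alkylation state before ring C exists.

Key step: step 7

## Remarks on the chemistry before the steps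

- The antipode of the chiral acid that delivers (2S) cannot be predicted and would be chosen in a screen; both are available from (R)- and (S)-BINOL.
- Compound 10 is drawn as the neutral E heterodiene; under the acid it should react as its O-protonated form, the hydroxyaryl oxocarbenium ion paired with the chiral anion.
- Compound 12 is expected as a mixture of C4 epimers, both of which give 13.

## Steps

Step 1
Reactants: 1 3,4,5-trimethoxyphenol
Product: 2 2-hydroxy-4,5,6-trimethoxybenzaldehyde
Conditions: MgCl2, Et3N, (CH2O)n, MeCN, reflux; then 1 M HCl
Reagents that add atoms: paraformaldehyde (as formaldehyde), C=O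
Why: Magnesium-phenoxide-directed ortho-formylation (Casnati–Skattebøl); the two ortho positions of 1 are equivalent, so one aldehyde should form, and a second equivalent of formaldehyde accepts the hydride.

Step 2
Reactants: 2 2-hydroxy-4,5,6-trimethoxybenzaldehyde
Product: 3 3-bromo-2-hydroxy-4,5,6-trimethoxybenzaldehyde
Conditions: NBS, MeCN, 0 °C to rt
Reagents that add atoms: N-bromosuccinimide, O=C1CCC(=O)N1Br
Why: Electrophilic aromatic bromination; C3 is the only unsubstituted ring carbon and is activated by the ortho hydroxyl, the ortho methoxy and the para methoxy group, so no regiochemical choice arises.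

Step 3
Reactants: 3 3-bromo-2-hydroxy-4,5,6-trimethoxybenzaldehyde
Product: 4 2-hydroxy-3,4,5,6-tetramethoxybenzaldehyde
Conditions: NaOMe (6 equiv), CuBr (0.3 equiv), MeOH/DMF, 110 °C; then aq. HCl
Reagents that add atoms: sodium methoxide, [Na+].[O-]C
Why: Copper-mediated Ullmann-type methoxylation of an aryl bromide; the substrate reacts as its sodium phenoxide, whose aldehyde is inert to methoxide, as in the methoxylation of ortho-bromophenol aldehydes such as 5-bromovanillin.

Step 4
Reactants: 4 2-hydroxy-3,4,5,6-tetramethoxybenzaldehyde; 5 trimethyl orthoformate
Product: 6 2-(dimethoxymethyl)-3,4,5,6-tetramethoxyphenol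
Conditions: HC(OMe)3 (5 equiv), MeOH, Amberlyst-15 (cat.), rt; filter through K2CO3, evaporate cold, use crude at once
Reagents that add atoms: trimethyl orthoformate (reactant 5), COC(OC)OC; methanol (solvent, exchanges into the acetal), CO
Why: Acid-catalysed acetalisation driven by the orthoformate as water scavenger; in methanol any quinone methide that forms is recaptured to 6, and removing the resin acid before concentration should keep the free-phenol acetal intact.

Step 5
Reactants: 7 2-hydroxy-6-methoxybenzaldehyde
Product: 8 2-(benzyloxy)-6-methoxybenzaldehyde
Conditions: BnBr, K2CO3, DMF, 50 °C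
Reagents that add atoms: benzyl bromide, BrCc1ccccc1
Why: Williamson ether synthesis on the phenoxide; the benzyl ether withstands the Wittig base and the Brønsted acids of steps 7 and 8 and is removed in step 10.

Step 6
Reactants: 8 2-(benzyloxy)-6-methoxybenzaldehyde
Product: 9 1-(benzyloxy)-3-methoxy-2-vinylbenzene
Conditions: Ph3PCH3Br, KOtBu, THF, 0 °C to rt
Reagents that add atoms: methyltriphenylphosphonium bromide, C[P+](c1ccccc1)(c1ccccc1)c1ccccc1.[Br-]
Why: Wittig methylenation; the unstabilised ylide is small enough for the 2,6-disubstituted aldehyde, which has no α-hydrogen to lose, and a terminal alkene raises no geometric question.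

Step 7
Reactants: 6 2-(dimethoxymethyl)-3,4,5,6-tetramethoxyphenol; 9 1-(benzyloxy)-3-methoxy-2-vinylbenzene
Product: 11 (2S,4S)-2-[2-(benzyloxy)-6-methoxyphenyl]-4,5,6,7,8-pentamethoxychromane (2,4-cis), via ortho-quinone methide 10 (not isolated)
Conditions: BINOL-derived imidodiphosphorimidate (IDPi) acid with N-triflyl groups (5 mol %), 9 (2 equiv), 5 Å MS, toluene, −40 °C, slow addition of 6; then Et3N
Reagents that add atoms: none
Why: Proposed new method: the chiral acid protonates one acetal oxygen of 6 and methanol leaves, giving the O-protonated form of 10, a hydroxyaryl oxocarbenium ion paired with the confined chiral anion that also holds the phenolic OH by a hydrogen bond. The CH2 terminus of 9 attacks the oxocarbenium carbon (future C4), and the developing C2 cation, stabilised by the two ortho alkoxy groups of ring B, is taken by the phenolic oxygen in a concerted but asynchronous inverse-demand [4+2] that returns ring A to aromaticity. The closest known reactions are the achiral acid-promoted cycloadditions of salicylaldehyde-acetal-derived ortho-quinone methides with styrenes to cis-4-alkoxyflavans and the chiral Brønsted acid control of cycloadditions of ortho-quinone methides made from ortho-hydroxybenzyl alcohols; an acetal precursor under a chiral anion with a hexasubstituted ring A has not been shown. Ring C closes as the six-membered ring of a hetero-Diels–Alder reaction, with O1=C8a–C4a=C4 as the 4π unit and C2=C3 as the 2π unit; in the stepwise limit it is the closure of O1 onto the C2 cation. C2 is set by the counter-anion, which must leave one face of the styrene open to the bound heterodiene. C4 follows from C2 through the endo transition state of the E heterodiene, which places the aryl and methoxy groups cis, and its configuration is erased in step 9 in any case. Regioselectivity is secured by the polarisation of 9 (nucleophilic CH2, cation-stabilising aryl carbon); enantiofacial selectivity rests on the ion pair inside the catalyst pocket alone. Chemoselectivity over styrene oligomerisation is served by low temperature, excess 9 and slow addition of 6, and the sieves take up methanol so that it does not compete for the cation.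

Step 8
Reactants: 11 (2S,4S)-2-[2-(benzyloxy)-6-methoxyphenyl]-4,5,6,7,8-pentamethoxychromane
Product: 12 (2S)-2-[2-(benzyloxy)-6-methoxyphenyl]-5,6,7,8-tetramethoxychroman-4-ol (mixture of C4 epimers)
Conditions: PPTS (10 mol %), THF/H2O 3:1, rt to 40 °C
Reagents that add atoms: water, O
Why: SN1 solvolysis of a benzylic methyl ether; the C4 cation is stabilised by O1 and the C5 methoxy group (both ortho) and the C7 methoxy group (para) and is taken by water in large excess, while the less basic aryl ether oxygen at C2 should stay untouched under this weak acid.

Step 9
Reactants: 12 (2S)-2-[2-(benzyloxy)-6-methoxyphenyl]-5,6,7,8-tetramethoxychroman-4-ol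
Product: 13 (2S)-2-[2-(benzyloxy)-6-methoxyphenyl]-5,6,7,8-tetramethoxychroman-4-one
Conditions: Dess–Martin periodinane (1.5 equiv), NaHCO3, CH2Cl2, 0 °C to rt
Reagents that add atoms: none
Why: Dess–Martin oxidation of a secondary benzylic alcohol; both C4 epimers converge on one ketone, and the buffered, non-basic medium avoids retro-oxa-Michael opening, so C2 stays S.

Step 10
Reactants: 13 (2S)-2-[2-(benzyloxy)-6-methoxyphenyl]-5,6,7,8-tetramethoxychroman-4-one
Product: 15 (2S)-5-hydroxy-2-(2-hydroxy-6-methoxyphenyl)-6,7,8-trimethoxychroman-4-one, via debenzylated tetramethoxyflavanone 14 (not isolated)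
Conditions: BCl3 (5 equiv), C6HMe5 (3 equiv), CH2Cl2, −78 °C to 0 °C; then MeOH, aq. NaHCO3
Reagents that add atoms: none
Why: Lewis acid ether cleavage; at −78 °C BCl3 should remove the benzyl group as a cation that pentamethylbenzene traps (14, held as its boron aryloxide), and on warming the boron chelated between the C4 carbonyl and the C5 oxygen delivers chloride to that methyl group only. The other four methoxy groups have no chelating neighbour, and C2 is not part of either cleavage.

## Compound list

1 | 3,4,5-trimethoxyphenol | COc1cc(O)cc(OC)c1OC | starting material
2 | 2-hydroxy-4,5,6-trimethoxybenzaldehyde | COc1cc(O)c(C=O)c(OC)c1OC | intermediate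
3 | 3-bromo-2-hydroxy-4,5,6-trimethoxybenzaldehyde | COc1c(Br)c(O)c(C=O)c(OC)c1OC | intermediate
4 | 2-hydroxy-3,4,5,6-tetramethoxybenzaldehyde | COc1c(OC)c(O)c(C=O)c(OC)c1OC | intermediate
5 | trimethyl orthoformate | COC(OC)OC | starting material
6 | 2-(dimethoxymethyl)-3,4,5,6-tetramethoxyphenol | COC(OC)c1c(O)c(OC)c(OC)c(OC)c1OC | intermediate
7 | 2-hydroxy-6-methoxybenzaldehyde | COc1cccc(O)c1C=O | starting material
8 | 2-(benzyloxy)-6-methoxybenzaldehyde | COc1cccc(OCc2ccccc2)c1C=O | intermediate
9 | 1-(benzyloxy)-3-methoxy-2-vinylbenzene | COc1cccc(OCc2ccccc2)c1C=C | intermediate
10 | (E)-6-(methoxymethylidene)-2,3,4,5-tetramethoxycyclohexa-2,4-dien-1-one (ortho-quinone methide, not isolated) | CO/C=C1/C(=O)C(OC)=C(OC)C(OC)=C1OC | intermediate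
11 | (2S,4S)-2-[2-(benzyloxy)-6-methoxyphenyl]-4,5,6,7,8-pentamethoxychromane (2,4-cis) | COc1cccc(OCc2ccccc2)c1[C@@H]1C[C@H](OC)c2c(OC)c(OC)c(OC)c(OC)c2O1 | intermediate
12 | (2S)-2-[2-(benzyloxy)-6-methoxyphenyl]-5,6,7,8-tetramethoxychroman-4-ol (C4 epimers) | COc1cccc(OCc2ccccc2)c1[C@@H]1CC(O)c2c(OC)c(OC)c(OC)c(OC)c2O1 | intermediate
13 | (2S)-2-[2-(benzyloxy)-6-methoxyphenyl]-5,6,7,8-tetramethoxychroman-4-one | COc1cccc(OCc2ccccc2)c1[C@@H]1CC(=O)c2c(OC)c(OC)c(OC)c(OC)c2O1 | intermediate
14 | (2S)-2-(2-hydroxy-6-methoxyphenyl)-5,6,7,8-tetramethoxychroman-4-one (not isolated; in the flask as its boron aryloxide) | COc1cccc(O)c1[C@@H]1CC(=O)c2c(OC)c(OC)c(OC)c(OC)c2O1 | intermediate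
15 | (2S)-5-hydroxy-2-(2-hydroxy-6-methoxyphenyl)-6,7,8-trimethoxychroman-4-one | COc1cccc(O)c1[C@@H]1CC(=O)c2c(O)c(OC)c(OC)c(OC)c2O1 | target

## Step count and least certain steps

Total: 10 steps. Longest linear sequence: 8 steps (steps 1, 2, 3, 4, 7, 8, 9, 10 from phenol 1); the ring B branch contributes steps 5 and 6.

**Step 7 (key step, proposed new method).** The most likely failure is poor enantiofacial selectivity. The hexasubstituted heterodiene may sit loosely in the catalyst pocket or not enter it at all, and the very easily ionised acetal may then react through an unselective background path. Two further losses are possible: acid-induced oligomerisation of the electron-rich styrene, and erosion of the C2 configuration through reversible ionisation of the C2–O1 bond of the product under the strong acid.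
- Fallback by known chemistry, setting out from 6 and 9 and coming back at 11: the cycloaddition is run with an achiral strong acid (TfOH, 5 mol %, CH2Cl2, −40 °C). This is the established racemic reaction and should give the cis adduct as 11 together with its antipode, (2R,4R)-2-[2-(benzyloxy)-6-methoxyphenyl]-4,5,6,7,8-pentamethoxychromane F1. The two are separated by preparative chromatography on a polysaccharide chiral stationary phase, and 11 goes on to step 8.

**Step 10.** The most likely failure is Lewis-acid-assisted opening of ring C. Boron bound to the C4 carbonyl makes O1 a leaving group, the 2,6-dioxygenated ring B stabilises the C2 cation, and reclosure of the resulting chalcone would lose the configuration. Cleavage of a second methoxy group on prolonged warming is the lesser concern.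
- Fallback, setting out from 4 and coming back at 15: the C5 oxygen is unmasked on the achiral aldehyde and carried as a second benzyl ether, so that no Lewis acid meets the flavanone.
- BCl3 in CH2Cl2 at −78 to 0 °C should cleave the methoxy group ortho to the formyl group of 4 through the same chelate, giving the symmetric 2,6-dihydroxy-3,4,5-trimethoxybenzaldehyde F2.
- One equivalent of BnBr with K2CO3 in acetone should alkylate one of the two equivalent hydroxyls and stop, because the remaining one is held in the hydrogen bond to the aldehyde. This gives 2-(benzyloxy)-6-hydroxy-3,4,5-trimethoxybenzaldehyde F3.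
- Acetalisation with 5 as in step 4 gives 3-(benzyloxy)-2-(dimethoxymethyl)-4,5,6-trimethoxyphenol F4.
- Cycloaddition with 9 as in step 7 gives (2S,4S)-5-(benzyloxy)-2-[2-(benzyloxy)-6-methoxyphenyl]-4,6,7,8-tetramethoxychromane F5.
- Hydrolysis as in step 8 gives (2S)-5-(benzyloxy)-2-[2-(benzyloxy)-6-methoxyphenyl]-6,7,8-trimethoxychroman-4-ol F6.
- Dess–Martin oxidation gives (2S)-5-(benzyloxy)-2-[2-(benzyloxy)-6-methoxyphenyl]-6,7,8-trimethoxychroman-4-one F7.
- Hydrogenolysis (H2, Pd/C, EtOAc, rt) removes both benzyl groups and gives 15.

**Step 8.** The most likely failure is E1 loss of a proton from C3 of the C4 cation, giving the flav-3-ene instead of capture by water. It is favoured by the relief of peri strain between the C4 and C5 substituents. Slow ionisation at C2 is a secondary risk if the acid is too strong.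
- Fallback, setting out from 11 and coming back at 13: DDQ (1.2 equiv) in CH2Cl2/H2O at 0 °C should abstract the hydride at C4, the most electron-rich benzylic C–H. Water hydrolyses the resulting oxocarbenium ion to ketone 13, so that no cation with a free C3–H lifetime is needed and step 9 is skipped. This fallback makes no new compound (F0).

**Step 4.** The most likely failure is loss of methanol from the free-phenol acetal during concentration, followed by self-condensation of the quinone methide, or reversion to 4 on contact with moisture. The ring is electron-rich enough to ionise without added acid.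
- Fallback, setting out from 4, 5 and 9 and coming back at 11: the acetal is not isolated. Aldehyde, orthoformate and styrene are combined with the chiral acid and 5 Å MS in toluene, so that 6 forms and is consumed in the same flask; the three-component mode of this cycloaddition is the known racemic variant. This fallback makes no new compound (F0).

## Further compounds

F1 | step 7 | (2R,4R)-2-[2-(benzyloxy)-6-methoxyphenyl]-4,5,6,7,8-pentamethoxychromane (antipode of 11) | COc1cccc(OCc2ccccc2)c1[C@H]1C[C@@H](OC)c2c(OC)c(OC)c(OC)c(OC)c2O1
F2 | step 10 | 2,6-dihydroxy-3,4,5-trimethoxybenzaldehyde | COc1c(O)c(C=O)c(O)c(OC)c1OC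
F3 | step 10 | 2-(benzyloxy)-6-hydroxy-3,4,5-trimethoxybenzaldehyde | COc1c(O)c(C=O)c(OCc2ccccc2)c(OC)c1OC
F4 | step 10 | 3-(benzyloxy)-2-(dimethoxymethyl)-4,5,6-trimethoxyphenol | COC(OC)c1c(O)c(OC)c(OC)c(OC)c1OCc1ccccc1
F5 | step 10 | (2S,4S)-5-(benzyloxy)-2-[2-(benzyloxy)-6-methoxyphenyl]-4,6,7,8-tetramethoxychromane | COc1cccc(OCc2ccccc2)c1[C@@H]1C[C@H](OC)c2c(OCc3ccccc3)c(OC)c(OC)c(OC)c2O1
F6 | step 10 | (2S)-5-(benzyloxy)-2-[2-(benzyloxy)-6-methoxyphenyl]-6,7,8-trimethoxychroman-4-ol (C4 epimers) | COc1cccc(OCc2ccccc2)c1[C@@H]1CC(O)c2c(OCc3ccccc3)c(OC)c(OC)c(OC)c2O1
F7 | step 10 | (2S)-5-(benzyloxy)-2-[2-(benzyloxy)-6-methoxyphenyl]-6,7,8-trimethoxychroman-4-one | COc1cccc(OCc2ccccc2)c1[C@@H]1CC(=O)c2c(OCc3ccccc3)c(OC)c(OC)c(OC)c2O1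
F0 | step 8 | none | none
F0 | step 4 | none | none
A1 | alternative 1 | (S)-2-[2-hydroxy-6-(triisopropylsilyloxy)phenyl]-5,6,7,8-tetramethoxychroman-4-one | CC(C)[Si](C(C)C)(C(C)C)Oc1cccc(O)c1[C@@H]1CC(=O)c2c(OC)c(OC)c(OC)c(OC)c2O1
A2 | alternative 1 | (2S)-5,6,7,8-tetramethoxy-2-[(triisopropylsilyloxy)ethynyl]chroman-4-one | CC(C)[Si](C(C)C)(C(C)C)OC#C[C@@H]1CC(=O)c2c(OC)c(OC)c(OC)c(OC)c2O1
A3 | alternative 1 | cyclobut-2-en-1-one | O=C1CC=C1
A4 | alternative 2 | (2S,4S)-2-(2-isopropoxy-6-methoxyphenyl)-4-(tert-butyldimethylsilyloxy)-5-hydroxy-6,7,8-trimethoxychroman | COc1cccc(OC(C)C)c1[C@@H]1C[C@H](O[Si](C)(C)C(C)(C)C)c2c(O)c(OC)c(OC)c(OC)c2O1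
A5 | alternative 2 | 4-[(2S,4S)-4-(tert-butyldimethylsilyloxy)-2-(2-isopropoxy-6-methoxyphenyl)-3,4-dihydro-2H-pyran-6-yl]-2,3,4-trimethoxycyclobut-2-en-1-one | COc1cccc(OC(C)C)c1[C@@H]1C[C@H](O[Si](C)(C)C(C)(C)C)C=C(O1)C1(OC)C(OC)=C(OC)C1=O
A6 | alternative 3 | (S)-2-[2-(benzyloxy)-6-methoxyphenyl]-5,8-dihydroxy-6,7-dimethoxychroman-4-one | COc1cccc(OCc2ccccc2)c1[C@@H]1CC(=O)c2c(O)c(OC)c(OC)c(O)c2O1
A7 | alternative 3 | 2-[(3S)-3-(2-benzyloxy-6-methoxyphenyl)-3-hydroxypropanoyl]-5,6-dimethoxy-1,4-benzoquinone | COc1cccc(OCc2ccccc2)c1[C@@H](O)CC(=O)C1=CC(=O)C(OC)=C(OC)C1=O
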